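**Retrosynthetic overview**

1. Target 11 comes from its 7,5'-dibenzyl ether 10 by hydrogenolysis. Rings A and B are bought; ring C (the pyranone) is the only ring built, closed last at O1–C2 by oxidative cyclisation of the 2'-hydroxychalcone 8 (aldol union C2–C3 of ketone 5 and aldehyde 7).
2. Key disconnection: C8a–O1. Ring A is a 1,2,3,5-tetraoxygenated benzene whose fourth oxygen (O1 on C8a) lies ortho to the C4 carbonyl. It is installed by C4=O-directed, Pd-catalysed C–H hydroxylation of the 2,3,4-trioxygenated acetophenone 3.
3. Feature used: C5 already carries OMe, so C8a–H is the only ortho C–H of the aryl ketone. Chelation therefore fixes the 5,6-dimethoxy-7-oxy pattern, which electrophilic acylation of a tetraoxygenated phenol cannot guarantee.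
4. Ketone 3 comes in two steps from gallacetophenone (4-O-benzylation, then 2,3-di-O-methylation); aldehyde 7 comes in one step from 3-hydroxy-4,5-dimethoxybenzaldehyde.

Key step: step 3

Remark: the target has no stereocentre and no stereogenic double bond, so "single enantiomer" is taken to mean the one achiral structure given. The E-alkene of 8 and the racemic centre of 9 are erased in step 6.

**Route**

Step 1
Reactants: 1 1-(2,3,4-trihydroxyphenyl)ethan-1-one (gallacetophenone)
Product: 2 1-[4-(benzyloxy)-2,3-dihydroxyphenyl]ethan-1-one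
Conditions: BnBr (1.05 equiv), NaHCO3 (1.5 equiv), DMF, 40 °C, N2
Reagents that add atoms: benzyl bromide, BrCc1ccccc1
Why: Williamson etherification with a weak base should alkylate only the 4-OH, the most acidic phenol (para to the acetyl group and not hydrogen-bonded), while the 2-OH is held in a chelate with the carbonyl and the 3-OH is the least acidic.

Step 2
Reactants: 2 1-[4-(benzyloxy)-2,3-dihydroxyphenyl]ethan-1-one
Product: 3 1-[4-(benzyloxy)-2,3-dimethoxyphenyl]ethan-1-one
Conditions: MeI (3 equiv), K2CO3 (3 equiv), DMF, 50 °C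
Reagents that add atoms: iodomethane, CI
Why: Exhaustive Williamson methylation of the two remaining phenols, with the polar solvent and mild heating needed to break the chelate of the 2-OH.

Step 3
Reactants: 3 1-[4-(benzyloxy)-2,3-dimethoxyphenyl]ethan-1-one
Product: 5 1-[4-(benzyloxy)-6-hydroxy-2,3-dimethoxyphenyl]ethan-1-one, via aryl trifluoroacetate 4 (not isolated)
Conditions: Pd(TFA)2 (5–10 mol %), PhI(OTFA)2 (2 equiv), DCE, 80 °C; then aq. Na2S2O3, aq. NaHCO3/THF, rt
Reagents that add atoms: [bis(trifluoroacetoxy)iodo]benzene, O=C(OI(OC(=O)C(F)(F)F)c1ccccc1)C(F)(F)F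
Why: The acetyl oxygen (the later C4=O) binds electrophilic Pd(II) and delivers it to the only ortho C–H (the later C8a–H) to give a five-membered palladacycle, which PhI(OTFA)2 oxidises to a Pd(IV) trifluoroacetate; C–O reductive elimination gives aryl trifluoroacetate 4, cleaved to phenol 5 in the mild basic work-up. The closest known reaction type is the Pd(II)/Pd(IV) ketone-directed ortho-C–H hydroxylation of aryl ketones with iodine(III) or persulfate oxidants, established for acetophenones. No ring is closed and no stereocentre is formed. The step needs site selectivity for the later C8a over the later C8 (the electronically most activated position, ortho to OBn and para to OMe); chelation should secure it because only C8a–H is within reach of the carbonyl-bound palladium, and a second hydroxylation is impossible because the other ortho carbon carries the 5-OMe group. The new oxygen stays masked as the electron-poor trifluoroacetate until the oxidant is quenched, which should protect the para-methoxyphenol from oxidation to a quinone.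

Step 4
Reactants: 6 3-hydroxy-4,5-dimethoxybenzaldehyde
Product: 7 3-(benzyloxy)-4,5-dimethoxybenzaldehyde
Conditions: BnBr (1.1 equiv), K2CO3 (1.5 equiv), DMF, rt
Reagents that add atoms: benzyl bromide, BrCc1ccccc1
Why: Williamson etherification of the single phenol, so that the aldehyde is not deactivated as a phenoxide in the aldol step and both hydroxyls carry the same protecting group.

Step 5
Reactants: 5 1-[4-(benzyloxy)-6-hydroxy-2,3-dimethoxyphenyl]ethan-1-one; 7 3-(benzyloxy)-4,5-dimethoxybenzaldehyde
Product: 8 (E)-1-[4-(benzyloxy)-6-hydroxy-2,3-dimethoxyphenyl]-3-[3-(benzyloxy)-4,5-dimethoxyphenyl]prop-2-en-1-one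
Conditions: KOH (50% aq., excess), EtOH, rt; then dil. HCl
Reagents that add atoms: none
Why: Claisen–Schmidt condensation of the methyl ketone enolate with the non-enolisable aldehyde, with E1cB dehydration giving the thermodynamically favoured E-enone; partial closure to the flavanone on work-up would not matter, since step 6 converts both.

Step 6
Reactants: 8 (E)-1-[4-(benzyloxy)-6-hydroxy-2,3-dimethoxyphenyl]-3-[3-(benzyloxy)-4,5-dimethoxyphenyl]prop-2-en-1-one
Product: 10 7-(benzyloxy)-2-[3-(benzyloxy)-4,5-dimethoxyphenyl]-5,6-dimethoxy-4H-chromen-4-one, via racemic flavanone 9 (not isolated)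
Conditions: I2 (10 mol %), DMSO, 130 °C
Reagents that add atoms: none
Why: Iodine/DMSO oxidative cyclisation of a 2'-hydroxychalcone: 6-endo oxa-Michael addition of the phenol closes ring C to the racemic flavanone, iodination at C3 and loss of HI give the flavone, and DMSO reoxidises HI to I2 so that iodine stays catalytic.

Step 7
Reactants: 10 7-(benzyloxy)-2-[3-(benzyloxy)-4,5-dimethoxyphenyl]-5,6-dimethoxy-4H-chromen-4-one
Product: 11 7-hydroxy-2-(3-hydroxy-4,5-dimethoxyphenyl)-5,6-dimethoxy-4H-chromen-4-one (7,5'-dihydroxy-5,6,3',4'-tetramethoxyflavone)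
Conditions: H2 (1 atm), 10% Pd/C, EtOAc–MeOH, rt; stopped after uptake of 2 equiv H2
Reagents that add atoms: none
Why: Catalytic hydrogenolysis cleaves both aryl benzyl ethers, while the methyl ethers and the conjugated C2=C3 bond of the flavone should be inert at 1 atm and room temperature.

**Compound list**

1 | 1-(2,3,4-trihydroxyphenyl)ethan-1-one (gallacetophenone) | CC(=O)c1ccc(O)c(O)c1O | starting material
2 | 1-[4-(benzyloxy)-2,3-dihydroxyphenyl]ethan-1-one | CC(=O)c1ccc(OCc2ccccc2)c(O)c1O | intermediate
3 | 1-[4-(benzyloxy)-2,3-dimethoxyphenyl]ethan-1-one | CC(=O)c1ccc(OCc2ccccc2)c(OC)c1OC | intermediate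
4 | 2-acetyl-5-(benzyloxy)-3,4-dimethoxyphenyl trifluoroacetate | CC(=O)c1c(OC(=O)C(F)(F)F)cc(OCc2ccccc2)c(OC)c1OC | intermediate (not isolated)
5 | 1-[4-(benzyloxy)-6-hydroxy-2,3-dimethoxyphenyl]ethan-1-one | CC(=O)c1c(O)cc(OCc2ccccc2)c(OC)c1OC | intermediate
6 | 3-hydroxy-4,5-dimethoxybenzaldehyde | COc1cc(C=O)cc(O)c1OC | starting material
7 | 3-(benzyloxy)-4,5-dimethoxybenzaldehyde | COc1cc(C=O)cc(OCc2ccccc2)c1OC | intermediate
8 | (E)-1-[4-(benzyloxy)-6-hydroxy-2,3-dimethoxyphenyl]-3-[3-(benzyloxy)-4,5-dimethoxyphenyl]prop-2-en-1-one | COc1cc(/C=C/C(=O)c2c(O)cc(OCc3ccccc3)c(OC)c2OC)cc(OCc2ccccc2)c1OC | intermediate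
9 | rac-7-(benzyloxy)-2-[3-(benzyloxy)-4,5-dimethoxyphenyl]-5,6-dimethoxychroman-4-one (racemic at C2) | COc1cc(C2CC(=O)c3c(OC)c(OC)c(OCc4ccccc4)cc3O2)cc(OCc2ccccc2)c1OC | intermediate (not isolated)
10 | 7-(benzyloxy)-2-[3-(benzyloxy)-4,5-dimethoxyphenyl]-5,6-dimethoxy-4H-chromen-4-one | COc1cc(-c2cc(=O)c3c(OC)c(OC)c(OCc4ccccc4)cc3o2)cc(OCc2ccccc2)c1OC | intermediate
11 | 7-hydroxy-2-(3-hydroxy-4,5-dimethoxyphenyl)-5,6-dimethoxy-4H-chromen-4-one | COc1cc(-c2cc(=O)c3c(OC)c(OC)c(O)cc3o2)cc(O)c1OC | target

**Step count and risk**

Total step count: 7. Longest linear sequence: 6 (steps 1, 2, 3, 5, 6, 7); step 4 is the one-step branch.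

Steps most likely to fail:

Step 3 (key step). What may go wrong: non-directed oxidation of the electron-rich ring by the iodine(III) reagent at the most activated position, oxidation alpha to the ketone, acid- or oxidant-induced loss of the benzyl ether, or slow palladation because the ortho-methoxy group twists the acetyl group out of the ring plane. Fallback (classical acylation of a tetraoxygenated phenol instead of C–H oxygenation), setting out from 7 and returning at 5: Dakin-type Baeyer–Villiger oxidation of 7 with mCPBA in CH2Cl2 should give 3-(benzyloxy)-4,5-dimethoxyphenyl formate F1, which K2CO3 in MeOH/H2O should cleave to 3-(benzyloxy)-4,5-dimethoxyphenol F2. C-acetylation of F2 ortho to the free hydroxyl with AcOH/BF3·OEt2 at 80 °C (Friedel–Crafts/Fries type, through the BF2 chelate) should give 5. Acetylation at the other ortho position, next to the benzyloxy group, is expected to compete, so a chromatographic separation would be needed; this is the regiochemical weakness that step 3 is designed to avoid.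

Step 6. What may go wrong: electrophilic iodination of the activated C8 position, HI-promoted loss of the 5-O-methyl group (peri to the carbonyl) or of a benzyl group at 130 °C. Fallback (halogen-free, two discrete operations), setting out from 8 and returning at 10: NaOAc in refluxing EtOH should isomerise 8 to the racemic flavanone 9, which is isolated this time; DDQ in refluxing dioxane should then dehydrogenate 9 to 10 by hydride abstraction. This detour makes no compound outside the compound list (entry F0).

Step 5. What may go wrong: slow enolisation of the doubly ortho-substituted, hydrogen-bonded ketone, so that Cannizzaro consumption of the aldehyde competes and conversion stays incomplete. Fallback (Baker–Venkataraman route, which forms the C3–C2 bond by acyl transfer instead of aldol condensation and needs no oxidative cyclisation), setting out from 7 and 5 and returning at 10: Pinnick oxidation of 7 (NaClO2, NaH2PO4, 2-methyl-2-butene, t-BuOH/H2O) should give 3-(benzyloxy)-4,5-dimethoxybenzoic acid F3. Esterification of F3 with phenol 5 (EDC·HCl, DMAP, CH2Cl2) should give 2-acetyl-5-(benzyloxy)-3,4-dimethoxyphenyl 3-(benzyloxy)-4,5-dimethoxybenzoate F4. KOH in pyridine at 50 °C should rearrange F4 to 1-[4-(benzyloxy)-6-hydroxy-2,3-dimethoxyphenyl]-3-[3-(benzyloxy)-4,5-dimethoxyphenyl]propane-1,3-dione F5, and TsOH in refluxing toluene should cyclodehydrate F5 to 10.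

**Further compounds**

F1 | step 3 | 3-(benzyloxy)-4,5-dimethoxyphenyl formate | COc1cc(OC=O)cc(OCc2ccccc2)c1OC
F2 | step 3 | 3-(benzyloxy)-4,5-dimethoxyphenol | COc1cc(O)cc(OCc2ccccc2)c1OC
F0 | step 6 | none | none
F3 | step 5 | 3-(benzyloxy)-4,5-dimethoxybenzoic acid | COc1cc(C(=O)O)cc(OCc2ccccc2)c1OC
F4 | step 5 | 2-acetyl-5-(benzyloxy)-3,4-dimethoxyphenyl 3-(benzyloxy)-4,5-dimethoxybenzoate | CC(=O)c1c(OC(=O)c2cc(OC)c(OC)c(OCc3ccccc3)c2)cc(OCc2ccccc2)c(OC)c1OC
F5 | step 5 | 1-[4-(benzyloxy)-6-hydroxy-2,3-dimethoxyphenyl]-3-[3-(benzyloxy)-4,5-dimethoxyphenyl]propane-1,3-dione | COc1cc(C(=O)CC(=O)c2c(O)cc(OCc3ccccc3)c(OC)c2OC)cc(OCc2ccccc2)c1OC
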